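## The problem

The target is the 4-methoxybenzoate of a daucane-5,8,9-triol. A cyclopentane is cis-fused to a cycloheptane through C1 (quaternary, methyl) and C5 (tertiary carbinol); C4 carries an isopropyl group, C8 is a methyl carbinol and C9 the acylated secondary carbinol. Five stereocenters are needed. The C4 isopropyl, C5 hydroxyl, C1 methyl and C9 acyloxy groups lie on one face (β), while the C8 hydroxyl lies on the other, trans to both the C5 and the C9 oxygen. C4 is the only center that can be made early by asymmetric catalysis. Being next to C5, it can decide the face on which C5 is built; a rigid bridged frame can then control C1, and the C8 hydroxyl can direct the reduction at C9. C8 itself has no obvious controller. The two tertiary alcohols dehydrate easily, the C5 hydroxyl adds across the ring to any electrophilic C8, an α-ketol appears on the way, and the anisate does not survive base or hydride, so it is put on last. The enabling feature is that C5 and C8 both carry oxygen and face each other 1,4 across C6-C7, with C9 next to C8 also oxygenated. That is the imprint of a 3-oxidopyrylium that has taken up a two-carbon unit at its two α-carbons, the ring oxygen becoming the C5 hydroxyl and the oxide the C9 oxygen. An oxygen bridge can only place the C5 and C8 oxygens on one face, so the C8-O bond must later be broken and re-made from the other side.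

## Retrosynthesis

**Ester.** The acyl-oxygen bond at C9 of 26 is cut first, giving triol 24 and 4-methoxybenzoyl chloride 25. Doing this last keeps the base-labile ester out of every reductive and organometallic step. The forward reaction only has to pick the one secondary hydroxyl among two tertiary ones.

**C9 carbinol.** 24 is traced to α-hydroxy ketone 23 by removing the C9 hydride. A ketone at C9 is preferred to an alkene precursor because the neighbouring C8 hydroxyl can deliver hydride to its own face, which gives the trans diol directly.

**C8 oxygen.** The C8-O bond of 23 is cut to the silyl enol ether 21, which comes from hydroxy ketone 20. Oxidizing an enol derivative, with the C5 hydroxyl capped, avoids the transannular ether that an epoxide route would risk. The forward step must put oxygen on the α face.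

**Oxygen bridge.** 20 is the product of reductive C8-O cleavage of the bridged α-alkoxy ketone 19. Re-forming that bond in the retrosynthetic sense ties C5 and C8 together and turns a flexible hydroazulenone into a rigid 8-oxabicyclo[3.2.1]octanone. 19 is related to the alkene 18 and the vinyl sulfone 17 by trivial reductions.

**Angular methyl.** The C1-CH3 bond of 17 is cut to enone 15. In the bridged enone the exo face is the only open one, so a cuprate should deliver the methyl group cis to the C5 oxygen. This is far easier to control than building the quaternary center on a monocyclic ring.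

**Key disconnection.** Bonds C5-C6 and C7-C8 of 15 are cut together, giving the oxidopyrylium betaine 14 and ethynyl p-tolyl sulfone 13. This removes the seven-membered ring, two stereocenters and the whole oxygen pattern in one step, and leaves a flat bicyclic betaine with a single stereocenter. The forward reaction must add the alkyne anti to the C4 isopropyl group. 14 is generated from acetoxypyranone 12.

**Pyranone.** 12 and its hemiketal 11 are the Achmatowicz products of furyl carbinol 10, which is disconnected at the furan-carbinol bond to the fused furan 7 (via its lithio derivative 9) and acetaldehyde 8.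

**Cyclopentane.** 7 comes from ketone 6 by deoxygenation, and 6 from acid 4 by Friedel-Crafts closure of the bond between furan C3 and the acyl carbon, through acid chloride 5.

**Stereocenter.** Acid 4 and its ester 3 are cut at the bond between the furan and the isopropyl-bearing carbon, giving furan-2-ylboronic acid 1 and enoate 2. A catalytic asymmetric conjugate addition sets the one stereocenter from which all others derive.

## Roads not taken

**Alternative 1: semipinacol ring expansion.** The cut is the C1-C10 bond. In the forward sense BF3·OEt2 opens the epoxy alcohol A2 at its tertiary epoxide carbon while a ring carbon shifts from the carbinol carbon, giving the cycloheptenone A1.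
- Merits: the quaternary C1 is set stereospecifically from an enantioenriched epoxide by anti migration, the six-membered precursor is cheap, and the C8=C9 alkene and C5 carbonyl are in place. For C1 this road is better than the chosen plan, which must force a methyl group onto a hindered enone carbon.
- Weak points: the two ring methylenes on the carbinol carbon have similar migratory aptitude, so the regiochemistry of expansion is in doubt. The five-membered ring, with C4 and the C5 carbinol, must still be built on a flexible cycloheptenone with only remote control from C1. The C2 hydroxyl is surplus and must be deleted. The C8/C9 trans-diol must finally be made from an isolated alkene beside a free C5 hydroxyl.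
- Comparison: the chosen plan answers with a key step that delivers the ring, C5, and the oxygens at C5 and C9 together.

**Alternative 2: intramolecular Buchner reaction.** The cuts are C1-C5 and C1-C10. A chiral copper carbenoid from the α-methyl diazoketone A4 adds to the ipso/ortho bond of the anisyl ring and the norcaradiene opens to the dihydroazulenone A3.
- Merits: the whole bicyclic carbon skeleton arrives in one step from a simple aryl ketone, probably in fewer steps than the chosen plan needs to reach its key step.
- Weak points: α-alkyl diazoketones tend to undergo 1,2-hydride shift instead of cyclopropanation, and face control at the new quaternary carbon is less developed for such carbenoids. The product is a triene with an enol ether and a surplus C2 ketone. The C5 hydroxyl would have to be introduced at an sp2 ring-fusion carbon, and C8 and C9 built by separate redox steps, each with its own facial question.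
- Comparison: the chosen plan is longer up to the bicycle but arrives with C5-O and C9=O already in place and correctly related to C4.

**Alternative 3: carbonyl-ene cyclopentannulation.** The cut is C4-C5. Me2AlCl promotes the ene reaction of the trisubstituted side-chain alkene of cycloheptenone A6 with its ketone, giving the tertiary alcohol A5 with an isopropenyl group.
- Merits: C4 and C5 are set together through a cyclic transition state under the control of C1, which can itself be installed by a reliable catalytic asymmetric alkylation. This is probably the shortest road to the full skeleton, and in step count and in the handling of C1 it is as good as or better than the chosen plan.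
- Weak points: ketones are poor enophiles, and the ring alkene may compete in cationic side reactions. The end game must turn the C8=C9 alkene into the 8α-hydroxy-9β-ester. That requires α-face epoxidation and opening at the secondary carbon, under conditions where the C5 hydroxyl does not attack C8 to close the 5,8-ether.
- Comparison: the chosen plan meets the same C8 problem but from a C9 ketone. The oxygen then enters through an enol ether with the C5 hydroxyl capped, and the ketone allows a directed reduction.

Key step: step 8

Remark on the chemistry (assumption): the (R) antipode of BINAP is taken to give the (R) ester 3, following the accepted face model for rhodium-BINAP additions to (E)-enoates. If the sense proves opposite, the (S) ligand is used and nothing else changes.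

Notation: bicyclic compounds are named on the daucane skeleton (C1 carries the angular methyl C15, C4 the isopropyl group, C8 the methyl C14). "15-Nor" marks compounds that still lack the C1 methyl. β is the face of the seven-membered ring on which the C5 oxygen lies, α the opposite face. The C4 isopropyl group (4R) is β throughout. The SMILES strings in the compound list are authoritative.

## Route

Step 1
Reactants: 1 furan-2-ylboronic acid; 2 ethyl (E)-4-methylpent-2-enoate
Product: 3 ethyl (3R)-3-(furan-2-yl)-4-methylpentanoate
Conditions: [Rh(OH)((R)-BINAP)]2 (3 mol %), 1 (3 equiv, in portions), dioxane/H2O 10:1, 40 °C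
Reagents that add atoms: none
Why: Hayashi-Miyaura rhodium-catalysed asymmetric conjugate addition of a boronic acid to an (E)-enoate: the furyl-rhodium species inserts the enoate and the oxa-π-allyl rhodium is hydrolysed, the BINAP ligand choosing the enantioface at the future C4. The preformed hydroxo complex transmetalates at 40 °C, which should keep protodeboronation of the 2-furylboronic acid behind the productive pathway; the excess covers what is lost.

Step 2
Reactants: 3 ethyl (3R)-3-(furan-2-yl)-4-methylpentanoate
Product: 4 (3R)-3-(furan-2-yl)-4-methylpentanoic acid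
Conditions: LiOH·H2O, THF/MeOH/H2O, rt; then 1 M HCl
Reagents that add atoms: lithium hydroxide, [Li+].[OH-] (supplies the oxygen of the acid OH)
Why: Ester saponification; the stereocenter is β to the carboxyl group and cannot enolize.

Step 3
Reactants: 4 (3R)-3-(furan-2-yl)-4-methylpentanoic acid
Product: 6 (6R)-6-(propan-2-yl)-5,6-dihydro-4H-cyclopenta[b]furan-4-one, via acid chloride 5 (not isolated)
Conditions: (COCl)2, DMF (cat.), CH2Cl2, 0 °C to rt; evaporate; SnCl4 (1.1 equiv), CH2Cl2 (0.01 M), −78 to −20 °C
Reagents that add atoms: oxalyl chloride, ClC(=O)C(Cl)=O (gives the chlorine of intermediate 5; nothing of it remains in 6)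
Why: Intramolecular Friedel-Crafts acylation: the tethered acylium ion can only reach the adjacent furan C3, and high dilution at low temperature should hold back intermolecular attack at the free furan α-position. The stereocenter takes no part.

Step 4
Reactants: 6 (6R)-6-(propan-2-yl)-5,6-dihydro-4H-cyclopenta[b]furan-4-one
Product: 7 (6R)-6-(propan-2-yl)-5,6-dihydro-4H-cyclopenta[b]furan
Conditions: LiAlH4, AlCl3, Et2O, 0 °C to rt
Reagents that add atoms: none
Why: Mixed-hydride (LiAlH4/AlCl3) hydrogenolysis of an aryl ketone: the aluminium alkoxide ionizes with help from the furan oxygen and the cation is captured by hydride at C4, restoring the furan. The non-basic conditions avoid the vinylogous enolization that could epimerize C6 of 6.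

Step 5
Reactants: 7 (6R)-6-(propan-2-yl)-5,6-dihydro-4H-cyclopenta[b]furan; 8 acetaldehyde
Product: 10 1-[(6R)-6-(propan-2-yl)-5,6-dihydro-4H-cyclopenta[b]furan-2-yl]ethan-1-ol (both carbinol epimers), via 2-furyllithium 9 (not isolated)
Conditions: n-BuLi, THF, −78 to 0 °C; then 8, −78 °C; aq NH4Cl
Reagents that add atoms: n-butyllithium, [Li]CCCC (gives the lithium of intermediate 9; nothing of it remains in 10)
Why: α-Lithiation of a furan at its only free α-position, then 1,2-addition to the aldehyde. The carbinol center is formed without control because it is flattened again in step 8.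

Step 6
Reactants: 10 1-[(6R)-6-(propan-2-yl)-5,6-dihydro-4H-cyclopenta[b]furan-2-yl]ethan-1-ol
Product: 11 (7R)-7a-hydroxy-2-methyl-7-(propan-2-yl)-5,6,7,7a-tetrahydrocyclopenta[b]pyran-3(2H)-one (mixture at C2 and C7a)
Conditions: NBS, NaHCO3, NaOAc, THF/H2O 4:1, 0 °C
Reagents that add atoms: water, O
Why: Achmatowicz oxidative ring expansion of a furyl carbinol: bromonium-induced hydration opens the furan to the ene-dione and the side-chain hydroxyl closes onto the ring ketone as the pyranone hemiketal. The isopropyl-bearing center is untouched; the two new centers are mixtures that converge in step 8.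

Step 7
Reactants: 11 (7R)-7a-hydroxy-2-methyl-7-(propan-2-yl)-5,6,7,7a-tetrahydrocyclopenta[b]pyran-3(2H)-one
Product: 12 (7R)-2-methyl-3-oxo-7-(propan-2-yl)-2,3,5,6,7,7a-hexahydrocyclopenta[b]pyran-7a-yl acetate (mixture at C2 and C7a)
Conditions: Ac2O, pyridine, DMAP (cat.), CH2Cl2, 0 °C to rt
Reagents that add atoms: acetic anhydride, CC(=O)OC(C)=O
Why: DMAP-catalysed acetylation of the tertiary hemiketal hydroxyl, the usual activation of 6-substituted Achmatowicz products, gives the leaving group for betaine formation.

Step 8
Reactants: 12 (7R)-2-methyl-3-oxo-7-(propan-2-yl)-2,3,5,6,7,7a-hexahydrocyclopenta[b]pyran-7a-yl acetate; 13 ethynyl p-tolyl sulfone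
Product: 15 5β,8β-epoxy-6-[(4-methylphenyl)sulfonyl]-15-nordauca-1(10),6-dien-9-one (4R; 8-methyl α), via oxidopyrylium betaine 14 (not isolated)
Conditions: i-Pr2NEt (1.5 equiv, slow addition), 13 (3 equiv), CH2Cl2, 0 °C to rt
Reagents that add atoms: none
Why: The hindered amine removes the proton at C8 of 12 and acetate leaves from C5 through the ring oxygen, so the aromatic 3-oxidopyrylium betaine 14 forms in low stationary concentration. Its C5 and C8 termini act as a carbonyl-ylide-type four-electron unit and add suprafacially to the alkyne 13 in a concerted, thermally allowed six-electron (5+2) cycloaddition; the closest known reactions are the cycloadditions of betaines from Achmatowicz acetoxypyranones with activated alkenes and alkynes, including cases that create two fully substituted bridgeheads. The seven-membered carbocycle C1-C5-C6-C7-C8-C9-C10 is closed by this two-bond intermolecular annulation (C5-C6 and C7-C8 form together), not by a one-bond cyclization, and the same event closes the 2,5-dihydrofuran ring that holds the oxygen bridge. The new stereocenters C5 and C8 are set together because the bridge can span only one face; the face is chosen by the C4 isopropyl group on the carbon next to C5, which shields its own side of the flat betaine, so the alkyne bonds anti to it and the bridge oxygen ends up cis to the isopropyl group as the target requires. The sulfonyl-bearing carbon is expected to bond to C5 and the CH terminus to C8 on frontier-orbital grounds, but this regiochemistry is of no consequence because the sulfone is removed. The step needs facial selectivity and an intact C4 center: the first rests on the adjacent isopropyl group, the second on a hindered non-nucleophilic base, an excess of a very reactive alkyne and low temperature, which should let cycloaddition outrun proton exchange at C4 and dimerization of the betaine.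

Step 9
Reactants: 15 5β,8β-epoxy-6-[(4-methylphenyl)sulfonyl]-15-nordauca-1(10),6-dien-9-one
Product: 17 5β,8β-epoxy-6-[(4-methylphenyl)sulfonyl]dauc-6-en-9-one (1-methyl β), via silyl enol ether 16 (not isolated)
Conditions: Me2CuLi (from MeLi and CuI, 2 equiv), TMSCl, THF/Et2O, −78 to −40 °C; then aq NH4Cl, citric acid/MeOH
Reagents that add atoms: lithium dimethylcuprate, [Li+].C[Cu-]C; chlorotrimethylsilane, C[Si](C)(C)Cl (gives the silyl group of intermediate 16; nothing of it remains in 17)
Why: TMSCl-accelerated conjugate addition of a Gilman cuprate: the enone is activated through its carbonyl group and the vinyl sulfone is not, which should direct the methyl group to C1. Attack comes from the exo face, the side of the oxygen bridge, because the C6=C7 bridge with its sulfonyl group lies directly under the other face; the methyl group therefore ends up cis to the C5 oxygen (cis ring fusion). Mild acid hydrolyses the silyl enol ether 16.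

Step 10
Reactants: 17 5β,8β-epoxy-6-[(4-methylphenyl)sulfonyl]dauc-6-en-9-one
Product: 18 5β,8β-epoxydauc-6-en-9-one
Conditions: 6% Na/Hg, Na2HPO4, MeOH/THF, −20 °C
Reagents that add atoms: none
Why: Reductive desulfonylation of a vinyl sulfone by sodium amalgam in buffered methanol, as used in Julia-type chemistry: two electrons and a proton replace the sulfonyl group at an sp2 carbon, where β-elimination of the C5 oxygen is not possible. The aryl vinyl sulfone is reduced far more easily than the saturated ketone, and no enolizable stereocenter is present.

Step 11
Reactants: 18 5β,8β-epoxydauc-6-en-9-one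
Product: 19 5β,8β-epoxydaucan-9-one
Conditions: H2 (1 atm), 10% Pd/C, EtOAc, rt
Reagents that add atoms: none
Why: Catalytic hydrogenation of the strained cis-disubstituted bridge alkene; no stereocenter is formed.

Step 12
Reactants: 19 5β,8β-epoxydaucan-9-one
Product: 20 5β-hydroxydaucan-9-one (both C8 epimers)
Conditions: SmI2 (2.5 equiv), THF/MeOH, −78 °C
Reagents that add atoms: none
Why: SmI2 reduction of an α-alkoxy ketone: the ketyl expels the α-oxygen, the C8-O bond breaks and the samarium enolate is protonated, the bridge oxygen staying on C5 as the tertiary alcohol. C8 becomes a mixture that step 13 erases; the ketone may equilibrate with its 5,9-hemiketal without harm.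

Step 13
Reactants: 20 5β-hydroxydaucan-9-one
Product: 21 5β,9-bis(trimethylsilyloxy)dauc-8-ene
Conditions: TMSCl, NaI, Et3N, MeCN, rt to 40 °C
Reagents that add atoms: chlorotrimethylsilane, C[Si](C)(C)Cl
Why: Silyl enol ether formation under equilibrating conditions gives the more substituted C8=C9 isomer, the other α-carbon being a neopentyl methylene; the iodotrimethylsilane formed in situ also caps the tertiary C5 hydroxyl.

Step 14
Reactants: 21 5β,9-bis(trimethylsilyloxy)dauc-8-ene
Product: 23 5β,8α-dihydroxydaucan-9-one, via silyloxy epoxide 22 (not isolated)
Conditions: DMDO, acetone/CH2Cl2, −78 to −20 °C; then citric acid, MeOH, 0 °C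
Reagents that add atoms: dimethyldioxirane, CC1(C)OO1
Why: Rubottom oxidation: DMDO epoxidizes the electron-rich enol ether and mild acid opens the silyloxy epoxide 22 to the α-hydroxy ketone and removes both silyl groups. Attack is expected on the α face because the C1 methyl and the bulky C5 silyloxy group both stand on the β face and the capped hydroxyl cannot guide the oxidant there; this places the C8 hydroxyl α and the C8 methyl β.

Step 15
Reactants: 23 5β,8α-dihydroxydaucan-9-one
Product: 24 daucane-5β,8α,9β-triol
Conditions: Me4NBH(OAc)3, MeCN/AcOH 1:1, −20 °C
Reagents that add atoms: none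
Why: Hydroxyl-directed triacetoxyborohydride reduction (Saksena-Evans type): the reagent binds the C8 hydroxyl and delivers hydride to the α face of C9, so the new hydroxyl is β and trans to the C8 hydroxyl. Sterics point the same way, since the β face of C9 is flanked by the C8 and C1 methyl groups.

Step 16
Reactants: 24 daucane-5β,8α,9β-triol; 25 4-methoxybenzoyl chloride
Product: 26 (1R,4R,5S,8R,9R)-5,8-dihydroxydaucan-9-yl 4-methoxybenzoate (5β,8α-dihydroxydaucan-9β-yl 4-methoxybenzoate; CNP0244624.1)
Conditions: pyridine, DMAP (cat.), CH2Cl2, 0 °C to rt
Reagents that add atoms: none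
Why: DMAP-catalysed acylation; only the secondary C9 hydroxyl reacts, the two tertiary hydroxyls being inert under these conditions.

## Compound list

1 | furan-2-ylboronic acid | OB(O)c1ccco1 | starting material
2 | ethyl (E)-4-methylpent-2-enoate | CCOC(=O)/C=C/C(C)C | starting material
3 | ethyl (3R)-3-(furan-2-yl)-4-methylpentanoate | CCOC(=O)C[C@H](C(C)C)c1ccco1 | intermediate
4 | (3R)-3-(furan-2-yl)-4-methylpentanoic acid | OC(=O)C[C@H](C(C)C)c1ccco1 | intermediate
5 | (3R)-3-(furan-2-yl)-4-methylpentanoyl chloride | ClC(=O)C[C@H](C(C)C)c1ccco1 | intermediate (not isolated)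
6 | (6R)-6-(propan-2-yl)-5,6-dihydro-4H-cyclopenta[b]furan-4-one | O=C1C[C@H](C(C)C)c2occc12 | intermediate
7 | (6R)-6-(propan-2-yl)-5,6-dihydro-4H-cyclopenta[b]furan | CC(C)[C@H]1CCc2ccoc12 | intermediate
8 | acetaldehyde | CC=O | starting material
9 | [(6R)-6-(propan-2-yl)-5,6-dihydro-4H-cyclopenta[b]furan-2-yl]lithium | [Li]c1cc2CC[C@H](C(C)C)c2o1 | intermediate (not isolated)
10 | 1-[(6R)-6-(propan-2-yl)-5,6-dihydro-4H-cyclopenta[b]furan-2-yl]ethan-1-ol, both carbinol epimers | CC(O)c1cc2CC[C@H](C(C)C)c2o1 | intermediate
11 | (7R)-7a-hydroxy-2-methyl-7-(propan-2-yl)-5,6,7,7a-tetrahydrocyclopenta[b]pyran-3(2H)-one, mixture at C2 and C7a | CC1OC2(O)[C@@H](C(C)C)CCC2=CC1=O | intermediate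
12 | (7R)-2-methyl-3-oxo-7-(propan-2-yl)-2,3,5,6,7,7a-hexahydrocyclopenta[b]pyran-7a-yl acetate, mixture at C2 and C7a | CC1OC2(OC(C)=O)[C@@H](C(C)C)CCC2=CC1=O | intermediate
13 | ethynyl p-tolyl sulfone (1-(ethynylsulfonyl)-4-methylbenzene) | C#CS(=O)(=O)c1ccc(C)cc1 | starting material
14 | (7R)-2-methyl-7-(propan-2-yl)-6,7-dihydro-5H-cyclopenta[b]pyrylium-3-olate | Cc1[o+]c2[C@@H](C(C)C)CCc2cc1[O-] | intermediate (not isolated)
15 | 5β,8β-epoxy-6-[(4-methylphenyl)sulfonyl]-15-nordauca-1(10),6-dien-9-one (4R; 8-methyl α) | O=C1C=C2CC[C@H](C(C)C)[C@]23O[C@@]1(C)C=C3S(=O)(=O)c1ccc(C)cc1 | intermediate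
16 | 5β,8β-epoxy-6-[(4-methylphenyl)sulfonyl]-9-(trimethylsilyloxy)dauca-6,9-diene (1-methyl β) | C[Si](C)(C)OC1=C[C@@]2(C)CC[C@H](C(C)C)[C@]23O[C@@]1(C)C=C3S(=O)(=O)c1ccc(C)cc1 | intermediate (not isolated)
17 | 5β,8β-epoxy-6-[(4-methylphenyl)sulfonyl]dauc-6-en-9-one (1-methyl β) | O=C1C[C@@]2(C)CC[C@H](C(C)C)[C@]23O[C@@]1(C)C=C3S(=O)(=O)c1ccc(C)cc1 | intermediate
18 | 5β,8β-epoxydauc-6-en-9-one | O=C1C[C@@]2(C)CC[C@H](C(C)C)[C@]23O[C@@]1(C)C=C3 | intermediate
19 | 5β,8β-epoxydaucan-9-one | O=C1C[C@@]2(C)CC[C@H](C(C)C)[C@]23O[C@@]1(C)CC3 | intermediate
20 | 5β-hydroxydaucan-9-one, both C8 epimers | O=C1C[C@@]2(C)CC[C@H](C(C)C)[C@@]2(O)CCC1C | intermediate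
21 | 5β,9-bis(trimethylsilyloxy)dauc-8-ene | C[Si](C)(C)OC=1C[C@@]2(C)CC[C@H](C(C)C)[C@@]2(O[Si](C)(C)C)CCC=1C | intermediate
22 | 8α,9α-epoxy-5β,9β-bis(trimethylsilyloxy)daucane | C[Si](C)(C)O[C@]12C[C@@]3(C)CC[C@H](C(C)C)[C@@]3(O[Si](C)(C)C)CC[C@@]1(C)O2 | intermediate (not isolated)
23 | 5β,8α-dihydroxydaucan-9-one | O=C1C[C@@]2(C)CC[C@H](C(C)C)[C@@]2(O)CC[C@@]1(C)O | intermediate
24 | daucane-5β,8α,9β-triol | O[C@@H]1C[C@@]2(C)CC[C@H](C(C)C)[C@@]2(O)CC[C@@]1(C)O | intermediate
25 | 4-methoxybenzoyl chloride | COc1ccc(cc1)C(Cl)=O | starting material
26 | (1R,4R,5S,8R,9R)-5,8-dihydroxydaucan-9-yl 4-methoxybenzoate | COc1ccc(C(=O)O[C@@H]2C[C@@]3(C)CC[C@H](C(C)C)[C@@]3(O)CC[C@@]2(C)O)cc1 | target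

## Step count and least certain steps

Total: 16 steps. Longest linear sequence: 16 steps (from 1 and 2 to 26; 8, 13 and 25 are bought).

**Step 8 (key step).** The betaine carries an acidic hydrogen at C4, on the carbon attached to a pyrylium α-position. Reversible proton transfer to the alkylidene-pyranone tautomer before cycloaddition would erode the enantiomeric purity. The amine or the released acetate can also consume the Michael-accepting alkyne, and the betaine can dimerize if addition to a doubly substituted terminus is slow. The fallback removes the amine and the alkyne. It sets out from 12, which is heated in toluene at 110 °C with phenyl vinyl sulfoxide, an acetylene equivalent; the acetoxypyranone loses acetic acid thermally. The cycloadduct, 5β,8β-epoxy-6-(phenylsulfinyl)-15-nordauc-1(10)-en-9-one F7, loses benzenesulfenic acid by syn-elimination in the same pot and gives 5β,8β-epoxy-15-nordauca-1(10),6-dien-9-one F8. Addition of Me2CuLi/TMSCl to F8, which has no second acceptor, returns to the route at 18.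

**Step 1.** Protodeboronation of the 2-furylboronic acid may outrun transmetalation, the β-branched enoate inserts slowly, and the sense of induction rests on a model. The fallback sets out from 1. Commercial ethyl 4-methyl-3-oxopentanoate is converted (Tf2O, aqueous LiOH) into ethyl (2Z)-4-methyl-3-{[(trifluoromethyl)sulfonyl]oxy}pent-2-enoate F1. Suzuki coupling with 1 (Pd(PPh3)4, K3PO4, dioxane, 60 °C) gives ethyl (2Z)-3-(furan-2-yl)-4-methylpent-2-enoate F2. Asymmetric copper hydride conjugate reduction (CuCl, NaOtBu, p-tol-BINAP of the antipode that gives the R ester, polymethylhydrosiloxane) returns to the route at 3.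

**Step 3.** Acylation at the free furan α-position of a second molecule, and acid-induced polymerization of the furan, may compete with closure of the strained five-membered ketone. The fallback sets out from 4 and blocks that position with bromine, which later serves as the lithiation handle. NBS in DMF gives (3R)-3-(5-bromofuran-2-yl)-4-methylpentanoic acid F3. Oxalyl chloride gives its acid chloride F4. SnCl4 closes (6R)-2-bromo-6-(propan-2-yl)-5,6-dihydro-4H-cyclopenta[b]furan-4-one F5. LiAlH4/AlCl3 gives (6R)-2-bromo-6-(propan-2-yl)-5,6-dihydro-4H-cyclopenta[b]furan F6. Bromine-lithium exchange with n-BuLi at −78 °C returns to the route at 9, and acetaldehyde then gives 10.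

**Step 9.** C1 is doubly substituted, lies next to the quaternary C5 and must take the methyl group syn to the C4 isopropyl group, so addition may be slow. The cuprate could then attack C7 of the strained vinyl sulfone, after which the α-sulfonyl carbanion would expel the C5 oxygen and open the bridge. The fallback removes the sulfone before methylation, with the ketone masked as an alcohol. It sets out from 15. Luche reduction (NaBH4, CeCl3·7H2O, MeOH) gives 5β,8β-epoxy-6-[(4-methylphenyl)sulfonyl]-15-nordauca-1(10),6-dien-9α-ol F9. Na/Hg in buffered methanol gives 5β,8β-epoxy-15-nordauca-1(10),6-dien-9α-ol F10. Hydrogenation with RhCl(PPh3)3 saturates only the disubstituted bridge alkene and gives 5β,8β-epoxy-15-nordauc-1(10)-en-9α-ol F11. MnO2 gives 5β,8β-epoxy-15-nordauc-1(10)-en-9-one F12. Me2CuLi/TMSCl on F12, now the only acceptor, returns to the route at 19.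

**Step 14.** The seven-membered enol ether is flexible and both faces carry one pseudoaxial group in either chair, so the oxidant may approach from the β face or from both, giving the C8 epimer.

## Further compounds

F1 | step 1 | ethyl (2Z)-4-methyl-3-{[(trifluoromethyl)sulfonyl]oxy}pent-2-enoate | CCOC(=O)/C=C(\OS(=O)(=O)C(F)(F)F)C(C)C
F2 | step 1 | ethyl (2Z)-3-(furan-2-yl)-4-methylpent-2-enoate | CCOC(=O)/C=C(\c1ccco1)C(C)C
F3 | step 3 | (3R)-3-(5-bromofuran-2-yl)-4-methylpentanoic acid | OC(=O)C[C@H](C(C)C)c1ccc(Br)o1
F4 | step 3 | (3R)-3-(5-bromofuran-2-yl)-4-methylpentanoyl chloride | ClC(=O)C[C@H](C(C)C)c1ccc(Br)o1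
F5 | step 3 | (6R)-2-bromo-6-(propan-2-yl)-5,6-dihydro-4H-cyclopenta[b]furan-4-one | O=C1C[C@H](C(C)C)c2oc(Br)cc12
F6 | step 3 | (6R)-2-bromo-6-(propan-2-yl)-5,6-dihydro-4H-cyclopenta[b]furan | CC(C)[C@H]1CCc2cc(Br)oc12
F7 | step 8 | 5β,8β-epoxy-6-(phenylsulfinyl)-15-nordauc-1(10)-en-9-one (mixture at C6 and sulfur) | O=C1C=C2CC[C@H](C(C)C)[C@]23O[C@@]1(C)CC3S(=O)c1ccccc1
F8 | step 8 | 5β,8β-epoxy-15-nordauca-1(10),6-dien-9-one | O=C1C=C2CC[C@H](C(C)C)[C@]23O[C@@]1(C)C=C3
F9 | step 9 | 5β,8β-epoxy-6-[(4-methylphenyl)sulfonyl]-15-nordauca-1(10),6-dien-9α-ol | O[C@H]1C=C2CC[C@H](C(C)C)[C@]23O[C@@]1(C)C=C3S(=O)(=O)c1ccc(C)cc1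
F10 | step 9 | 5β,8β-epoxy-15-nordauca-1(10),6-dien-9α-ol | O[C@H]1C=C2CC[C@H](C(C)C)[C@]23O[C@@]1(C)C=C3
F11 | step 9 | 5β,8β-epoxy-15-nordauc-1(10)-en-9α-ol | O[C@H]1C=C2CC[C@H](C(C)C)[C@]23O[C@@]1(C)CC3
F12 | step 9 | 5β,8β-epoxy-15-nordauc-1(10)-en-9-one | O=C1C=C2CC[C@H](C(C)C)[C@]23O[C@@]1(C)CC3
A1 | alternative 1 | 2-[2-(tert-butyldimethylsilyloxy)-1-hydroxyethyl]-2,5-dimethylcyclohept-4-en-1-one | CC1=CC[C@@](C)([C@H](O)CO[Si](C)(C)C(C)(C)C)C(=O)CC1
A2 | alternative 1 | 1-[3-(tert-butyldimethylsilyloxymethyl)-2-methyloxiran-2-yl]-4-methylcyclohex-3-en-1-ol (carbinol configuration of no consequence) | CC1=CCC(O)(CC1)[C@]1(C)O[C@@H]1CO[Si](C)(C)C(C)(C)C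
A3 | alternative 2 | 3-isopropyl-6-methoxy-8a-methyl-3,8a-dihydroazulen-1(2H)-one | COC1=CC=C2[C@@H](C(C)C)CC(=O)[C@]2(C)C=C1
A4 | alternative 2 | 2-diazo-5-(4-methoxyphenyl)-6-methylheptan-3-one | CC(=[N+]=[N-])C(=O)C[C@H](C(C)C)c1ccc(OC)cc1
A5 | alternative 3 | 11,12-didehydrodauc-8-en-5-ol | CC1=CC[C@@]2(C)CC[C@H](C(C)=C)[C@@]2(O)CC1
A6 | alternative 3 | 2,5-dimethyl-2-(4-methylpent-3-en-1-yl)cyclohept-4-en-1-one | CC1=CC[C@@](C)(CCC=C(C)C)C(=O)CC1
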